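**Retrosynthetic overview**

1. Target ⇐ late, reagent- or conformation-controlled steps on a complete C15 skeleton: Shi epoxidation of C10=C11, trans-diaxial HCl opening of a 3β,4β-oxirane (Cl to C4, OH to C3), two angeloylations from one mixed anhydride, and CBS reduction of a C14=C7–C8(=O) enone.
2. Key disconnection, bond C6–C7: ring carbon C6 is joined to the exo-methylene carbon C7 on the crowded β-face that also carries O1, O2 and O3 (all-cis C6/C1/C2/C3). O1 and C8 stand 1,4 across this bond, so C8 is tied to O1 as a ketal and a C7 vinyl radical closes 5-exo onto C6 of a C3=C4–C5=C6 diene; C5 takes H and C3=C4 survives for the oxirane.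
3. Radical precursor ⇐ NBS bromoketalisation of a cis-diene-diol with 1-prenyl-1-methoxyallene (methoxyallene + prenyl bromide), which brings C7–C14 in one piece.
4. Diene-diol ⇐ toluene by enzymatic dearomatising cis-dihydroxylation: the C1–C6 ring, C15, the C1 and C2 stereocentres and the diene all come from the arene.
5. Ring order: carbocycle from the arene (never built); temporary oxolane O1–C8–C7–C6–C1 (closed in the key step, opened by ketal hydrolysis); ring oxirane C3–C4 (closed, later opened to the chlorohydrin); side-chain oxirane C10–C11 last.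

Key step: step 4

Remark (numbering): bisabolane numbering is used: ring C1 (free OH), C2 (O-angelate), C3 (OH and methyl C15), C4 (Cl), C5 (CH2), C6 (bears C7); side chain C7(=C14H2)–C8(O-angelate)–C9H2–C10–C11(C12, C13); β is the ring face that carries O1, O2, O3 and C7 in the target, and Cl and C15 are α.

Remark (assumption): the whole-cell toluene dioxygenase oxidation of step 1 is treated as a standard preparative reaction, with the nicotinamide cofactor recycled by the cells from glucose.

Remark (assumption): the ketal carbon C8 of compounds 7, 8, 9 and 12 is carried as both epimers, because step 8 removes this centre.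

Step 1
Reactants: 1 toluene
Product: 2 (1S,2R)-3-methylcyclohexa-3,5-diene-1,2-diol
Conditions: E. coli JM109(pDTG601) whole cells (toluene dioxygenase), glucose, air, mineral medium pH 7, 30 °C, toluene fed as vapour; EtOAc extraction
Reagents that add atoms: dioxygen, O=O
Why: Enzymatic dearomatising cis-dihydroxylation (toluene dioxygenase) adds both oxygens of O2 to C1 and C2 from one face with the enzyme fixing (1S,2R), so the flat arene becomes the C1–C6 ring with O1 and O2 on the β-face, C15 in place and the C3=C4–C5=C6 diene ready for steps 4 and 5.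

Step 2
Reactants: 3 methoxyallene; 4 prenyl bromide
Product: 6 3-methoxy-6-methylhepta-1,2,5-triene, via 1-lithio-1-methoxyallene 5 (not isolated)
Conditions: n-BuLi, THF, −78 to −40 °C; then 4, −78 to 0 °C
Reagents that add atoms: none
Why: α-Lithiation of an alkoxyallene next to oxygen followed by SN2 alkylation with the primary allylic bromide is a standard allenyl ether alkylation and creates no stereocentre.

Step 3
Reactants: 2 (1S,2R)-3-methylcyclohexa-3,5-diene-1,2-diol; 6 3-methoxy-6-methylhepta-1,2,5-triene
Product: 7 (1R,6S)-6-[(2-bromo-3-methoxy-6-methylhepta-1,5-dien-3-yl)oxy]-2-methylcyclohexa-2,4-dien-1-ol (ketal on O1, free O2–H; both C8 epimers)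
Conditions: NBS (1.2 equiv), 6 (1.5 equiv), 2,6-lutidine (0.2 equiv), CH2Cl2, −78 to −30 °C
Reagents that add atoms: N-bromosuccinimide, O=C1CCC(=O)N1Br
Why: Bromo-alkoxylation of an alkoxyallene (Ueno–Stork-type haloketalisation) should put Br+ on the central carbon of the most electron-rich π-system present, and the tertiary 2-bromoallyl oxocarbenium ion should then be trapped by the less hindered O1–H rather than by O2–H next to the methyl-bearing C3, the new ketal centre C8 being left uncontrolled.

Step 4
Reactants: 7 (1R,6S)-6-[(2-bromo-3-methoxy-6-methylhepta-1,5-dien-3-yl)oxy]-2-methylcyclohexa-2,4-dien-1-ol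
Product: 8 (1S,2R,6R)-8-methoxy-1,8-epoxybisabola-3,7(14),10-trien-2-ol (cis-fused 2-methoxy-3-methylideneoxolane on C1/C6; both C8 epimers)
Conditions: Bu3SnH (1.3 equiv, slow addition), Et3B (0.2 equiv)/air, toluene, 0 °C to rt
Reagents that add atoms: none
Why: Bu3Sn• abstracts bromine to give the σ-vinyl radical at C7, which adds to C6 of the C3=C4–C5=C6 diene, and the resulting C3–C4–C5 allyl radical takes hydrogen from Bu3SnH at C5, its less substituted terminus, so that the trisubstituted C3=C4 alkene needed for step 5 is kept. The closest known reaction type is the Ueno–Stork haloacetal radical cyclisation in its vinyl-radical form (2-bromoallyl acetals from alkoxyallenes giving 3-methylideneoxolanes), here run on a ketal and onto a diene. The one ring closed, the oxolane O1–C8–C7–C6–C1, forms in the 5-exo-trig mode, since 6-endo attack at C5 would give neither the small ring nor an allylic radical. The new stereocentre C6 is fixed by the tether: a five-membered ring fused to the cyclohexene can only be cis, so C7 is delivered to the β-face on which O1 stands, the hindered all-cis face that intermolecular reagents avoid. The step needs cyclisation to outrun direct reduction and 1,5-hydrogen transfer from C2–H, which the fast 5-exo addition to a diene and a low stannane concentration should secure, and it needs hydrogen transfer at C5 rather than C3, which the secondary against tertiary terminus and the more substituted alkene product favour. In this one operation the ring is joined to the whole side chain at its most hindered bond and all fifteen skeletal carbons are in place.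

Step 5
Reactants: 8 (1S,2R,6R)-8-methoxy-1,8-epoxybisabola-3,7(14),10-trien-2-ol
Product: 9 (1S,2S,3S,4R,6R)-3,4:1,8-diepoxy-8-methoxybisabola-7(14),10-dien-2-ol (3β,4β-oxirane; both C8 epimers)
Conditions: VO(acac)2 (5 mol %), t-BuOOH (1.5 equiv), CH2Cl2, 0 °C to rt
Reagents that add atoms: tert-butyl hydroperoxide, CC(C)(C)OO
Why: Hydroxyl-directed vanadium-catalysed epoxidation (Sharpless–Michaelson type) should deliver oxygen to C3=C4 from the face of the allylic O2–H, setting C3 and C4 with the oxirane β, while the undirected C10=C11 and the remote C7=C14 alkenes are left.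

Step 6
Reactants: 10 angelic acid
Product: 11 angelic 2,4,6-trichlorobenzoic anhydride
Conditions: 2,4,6-trichlorobenzoyl chloride (1.0 equiv), Et3N (1.05 equiv), toluene, rt; filtration of Et3N·HCl under argon; filtrate kept as a stock solution at −20 °C (the step is repeated on the scale of step 10 if the stock has aged)
Reagents that add atoms: 2,4,6-trichlorobenzoyl chloride, O=C(Cl)c1c(Cl)cc(Cl)cc1Cl
Why: Acylation of the triethylammonium carboxylate by the hindered aroyl chloride, the first stage of the Yamaguchi esterification, should give the mixed anhydride at room temperature without Z-to-E isomerisation of the angeloyl group, and this one reagent serves both angeloylations (steps 7 and 10).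

Step 7
Reactants: 9 (1S,2S,3S,4R,6R)-3,4:1,8-diepoxy-8-methoxybisabola-7(14),10-dien-2-ol; 11 angelic 2,4,6-trichlorobenzoic anhydride
Product: 12 (1S,2S,3R,4R,6R)-3,4:1,8-diepoxy-8-methoxybisabola-7(14),10-dien-2-yl angelate (both C8 epimers)
Conditions: 11 (2 equiv, toluene solution from step 6), Et3N (2.5 equiv), toluene, 80 °C
Reagents that add atoms: none
Why: Yamaguchi-type mixed-anhydride esterification without DMAP, the usual way to make angelates without Z-to-E isomerisation to tiglates, should transfer the unhindered angeloyl group to the only free hydroxyl (O2) with retention at C2, the amine buffering the liberated acid so that the ketal and the oxirane survive and the cis relation of O2 and the oxirane ruling out Payne-type migration.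

Step 8
Reactants: 12 (1S,2S,3R,4R,6R)-3,4:1,8-diepoxy-8-methoxybisabola-7(14),10-dien-2-yl angelate
Product: 13 (1S,2S,3R,4R,6R)-3,4-epoxy-1-hydroxy-8-oxobisabola-7(14),10-dien-2-yl angelate
Conditions: PPTS (0.2 equiv), acetone–H2O 9:1, rt
Reagents that add atoms: water, O
Why: Mild acid hydrolysis of the mixed methyl ketal through its oxocarbenium ion should release the C8 ketone and O1–H at once without touching a stereocentre, the acyloxy-deactivated oxirane and the ester should tolerate pyridinium tosylate, and opening the ketal while O3 is still locked in the oxirane avoids an intramolecular O1,O3-ketal.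

Step 9
Reactants: 13 (1S,2S,3R,4R,6R)-3,4-epoxy-1-hydroxy-8-oxobisabola-7(14),10-dien-2-yl angelate
Product: 14 (1S,2S,3R,4R,6R,8S)-3,4-epoxy-1,8-dihydroxybisabola-7(14),10-dien-2-yl angelate
Conditions: (R)-2-methyl-CBS-oxazaborolidine (0.5 equiv), catecholborane (3 equiv), toluene, −78 °C; then MeOH, aq. NaHCO3
Reagents that add atoms: none
Why: Corey–Bakshi–Shibata reduction under reagent control, in which the branched alkenyl carbon C7 acts as the large and the C9 methylene as the small substituent, should give (8S) with the (R)-catalyst, and catecholborane at −78 °C should leave the alkenes, the ester and the oxirane alone.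

Step 10
Reactants: 14 (1S,2S,3R,4R,6R,8S)-3,4-epoxy-1,8-dihydroxybisabola-7(14),10-dien-2-yl angelate; 11 angelic 2,4,6-trichlorobenzoic anhydride
Product: 15 (1S,2S,3R,4R,6R,8S)-3,4-epoxy-1-hydroxybisabola-7(14),10-diene-2,8-diyl diangelate
Conditions: 11 (1.2 equiv, toluene solution from step 6), Et3N (1.5 equiv), toluene, 60 °C
Reagents that add atoms: none
Why: The same mixed-anhydride angeloylation should take the acyclic allylic O8–H, with retention at C8, in preference to the axial O1–H, which is flanked by the C2 ester and the C6 branch.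

Step 11
Reactants: 15 (1S,2S,3R,4R,6R,8S)-3,4-epoxy-1-hydroxybisabola-7(14),10-diene-2,8-diyl diangelate
Product: 16 (1S,2S,3S,4S,6R,8S)-4-chloro-1,3-dihydroxybisabola-7(14),10-diene-2,8-diyl diangelate
Conditions: pyridinium chloride (3 equiv), CH2Cl2, 0 °C to rt
Reagents that add atoms: pyridinium chloride, [Cl-].c1cc[nH+]cc1
Why: Trans-diaxial (Fürst–Plattner) epoxide opening by chloride under buffered acid should occur at secondary C4 from the α-face, because only this attack leads directly to a chair with the C6 side chain equatorial (the behaviour of trans-limonene-oxide-type epoxides) and C3 is fully substituted and deactivated by the C2 acyloxy group, so inversion at C4 gives 4α-Cl and retention at C3 gives 3β-OH.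

Step 12
Reactants: 16 (1S,2S,3S,4S,6R,8S)-4-chloro-1,3-dihydroxybisabola-7(14),10-diene-2,8-diyl diangelate
Product: 17 (1S,2S,3S,4S,6R,8S,10R)-4-chloro-10,11-epoxy-1,3-dihydroxybisabol-7(14)-ene-2,8-diyl diangelate (CNP0158207.1)
Conditions: D-fructose-derived Shi ketone (1.0 equiv), Oxone, NaHCO3, MeCN–aq. Na2EDTA (pH about 8), 0 °C
Reagents that add atoms: potassium peroxymonosulfate (active component of Oxone), [K+].[O-]S(=O)(=O)OO
Why: Shi asymmetric epoxidation should let the chiral dioxirane react with the electron-rich trisubstituted C10=C11 alkene through the spiro transition state that gives the (10R)-oxirane, while the 1,1-disubstituted C7=C14 and the conjugated angelate alkenes are poor substrates and the near-neutral pH spares the chlorohydrin.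

**Compound list**

1 | toluene | Cc1ccccc1 | starting material
2 | (1S,2R)-3-methylcyclohexa-3,5-diene-1,2-diol | CC1=CC=C[C@H](O)[C@@H]1O | intermediate
3 | methoxyallene (1-methoxypropa-1,2-diene) | COC=C=C | starting material
4 | prenyl bromide (1-bromo-3-methylbut-2-ene) | CC(C)=CCBr | starting material
5 | 1-lithio-1-methoxyallene | [Li]C(OC)=C=C | intermediate
6 | 3-methoxy-6-methylhepta-1,2,5-triene | C=C=C(OC)CC=C(C)C | intermediate
7 | (1R,6S)-6-[(2-bromo-3-methoxy-6-methylhepta-1,5-dien-3-yl)oxy]-2-methylcyclohexa-2,4-dien-1-ol (both C8 epimers) | CC1=CC=C[C@H](OC(OC)(CC=C(C)C)C(Br)=C)[C@@H]1O | intermediate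
8 | (1S,2R,6R)-8-methoxy-1,8-epoxybisabola-3,7(14),10-trien-2-ol (both C8 epimers) | CC1=CC[C@@H]2C(=C)C(OC)(CC=C(C)C)O[C@@H]2[C@@H]1O | intermediate
9 | (1S,2S,3S,4R,6R)-3,4:1,8-diepoxy-8-methoxybisabola-7(14),10-dien-2-ol (both C8 epimers) | C[C@@]12O[C@@H]1C[C@@H]3C(=C)C(OC)(CC=C(C)C)O[C@@H]3[C@@H]2O | intermediate
10 | angelic acid ((Z)-2-methylbut-2-enoic acid) | C/C=C(/C)C(=O)O | starting material
11 | angelic 2,4,6-trichlorobenzoic anhydride | C/C=C(/C)C(=O)OC(=O)c1c(Cl)cc(Cl)cc1Cl | intermediate
12 | (1S,2S,3R,4R,6R)-3,4:1,8-diepoxy-8-methoxybisabola-7(14),10-dien-2-yl angelate (both C8 epimers) | C[C@@]12O[C@@H]1C[C@@H]3C(=C)C(OC)(CC=C(C)C)O[C@@H]3[C@@H]2OC(=O)/C(C)=C\C | intermediate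
13 | (1S,2S,3R,4R,6R)-3,4-epoxy-1-hydroxy-8-oxobisabola-7(14),10-dien-2-yl angelate | C=C(C(=O)CC=C(C)C)[C@H]1C[C@H]2O[C@@]2(C)[C@@H](OC(=O)/C(C)=C\C)[C@H]1O | intermediate
14 | (1S,2S,3R,4R,6R,8S)-3,4-epoxy-1,8-dihydroxybisabola-7(14),10-dien-2-yl angelate | C=C([C@H](CC=C(C)C)O)[C@H]1C[C@H]2O[C@@]2(C)[C@@H](OC(=O)/C(C)=C\C)[C@H]1O | intermediate
15 | (1S,2S,3R,4R,6R,8S)-3,4-epoxy-1-hydroxybisabola-7(14),10-diene-2,8-diyl diangelate | C=C([C@H](CC=C(C)C)OC(=O)/C(C)=C\C)[C@H]1C[C@H]2O[C@@]2(C)[C@@H](OC(=O)/C(C)=C\C)[C@H]1O | intermediate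
16 | (1S,2S,3S,4S,6R,8S)-4-chloro-1,3-dihydroxybisabola-7(14),10-diene-2,8-diyl diangelate | C=C([C@H](CC=C(C)C)OC(=O)/C(C)=C\C)[C@H]1C[C@H](Cl)[C@@](C)(O)[C@@H](OC(=O)/C(C)=C\C)[C@H]1O | intermediate
17 | (1S,2S,3S,4S,6R,8S,10R)-4-chloro-10,11-epoxy-1,3-dihydroxybisabol-7(14)-ene-2,8-diyl diangelate (CNP0158207.1) | C=C([C@H](C[C@H]1OC1(C)C)OC(=O)/C(C)=C\C)[C@H]1C[C@H](Cl)[C@@](C)(O)[C@@H](OC(=O)/C(C)=C\C)[C@H]1O | target

**Step count**

Total steps: 12. Longest linear sequence: 10 (steps 1, 3–5 and 7–12, from toluene); step 2 makes the tether reagent and step 6 the acylating agent used in steps 7 and 10.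

**Three steps most likely to fail**

1. Step 4 (key step). The σ-vinyl radical next to the fully substituted ketal carbon may be reduced, or may shift hydrogen from C2–H, before it closes. Hydrogen transfer to the allyl radical may occur in part at C3, and the borane initiator may ionise the ketal. The fallback sets out from 2 and comes back at 13. It keeps the tether idea but uses the silicon-tethered vinyl-radical cyclisation, and makes the C7–C8 bond afterwards by carbonyl addition. Diol 2 would be silylated at the less hindered O1 with the known reagent (1-bromovinyl)chlorodimethylsilane F1 (imidazole, CH2Cl2, −78 °C) to give the O1 (1-bromovinyl)dimethylsilyl ether F2. Bu3SnH/Et3B should close its α-silylvinyl radical 5-exo onto C6 to give the cis-fused cyclic vinylsiloxane F3. O2-directed VO(acac)2/t-BuOOH epoxidation should give the 3β,4β-epoxy siloxane F4, and angeloylation with 11 (as in step 7) its 2-O-angelate F5. Iododesilylation (NIS, MeCN, 0 °C; the O1–Si bond is hydrolysed on work-up) should give the 7-iodoalkene F6. Nozaki–Hiyama–Kishi coupling (CrCl2, cat. NiCl2, DMSO) with 4-methylpent-3-enal F7 (Dess–Martin oxidation of commercial 4-methylpent-3-en-1-ol) would form C7–C8 as the C8-epimeric allylic alcohols F8. MnO2 oxidation of this allylic alcohol should give 13, where the CBS step sets C8.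

2. Step 3. The oxocarbenium ion may be trapped by O2–H as well as O1–H, and NBS may brominate the diene. The fallback sets out from 2 and comes back at 8; it fixes the site by protecting groups instead of by inherent selectivity. TBSCl/imidazole (DMF, −20 °C) should silylate the less hindered O1–H to give the 1-O-TBS ether F9. Ac2O/pyridine should give the 1-O-TBS-2-O-acetyl diol F10. TBAF buffered with AcOH should give the 2-O-acetyl diol F11, whose only free hydroxyl is O1–H. NBS and 6 should then give the 2-O-acetyl bromoketal F12, and Bu3SnH/Et3B the cyclised 2-O-acetate F13. K2CO3 in MeOH should remove the acetate to give 8.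

3. Step 10. The acylation may lose site selectivity (attack at O1–H), or the C2 angelate may migrate to O1 under warm basic conditions. The fallback sets out from 13 and comes back at 15. TESCl/imidazole (DMF, 0 °C) should silylate the only free hydroxyl to give the 1-O-TES enone F14. The CBS reduction of step 9 should give the 1-O-TES allylic alcohol F15, and angeloylation with 11, now without a competing hydroxyl, the 1-O-TES diangelate F16. TBAF buffered with AcOH (THF, 0 °C) should then give 15.

**Further compounds**

F1 | step 4 | (1-bromovinyl)chlorodimethylsilane | C=C(Br)[Si](C)(C)Cl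
F2 | step 4 | (1S,2R)-1-O-[(1-bromovinyl)dimethylsilyl]-3-methylcyclohexa-3,5-diene-1,2-diol | CC1=CC=C[C@H](O[Si](C)(C)C(Br)=C)[C@@H]1O
F3 | step 4 | cis-fused cyclic vinylsiloxane (O1–SiMe2–C7(=C14H2)–C6; free O2–H; C3=C4) | CC1=CC[C@@H]2C(=C)[Si](C)(C)O[C@@H]2[C@@H]1O
F4 | step 4 | 3β,4β-epoxide of F3 | C[C@@]12O[C@@H]1C[C@@H]3C(=C)[Si](C)(C)O[C@@H]3[C@@H]2O
F5 | step 4 | 2-O-angelate of F4 | C[C@@]12O[C@@H]1C[C@@H]3C(=C)[Si](C)(C)O[C@@H]3[C@@H]2OC(=O)/C(C)=C\C
F6 | step 4 | 7-iodoalkene (C6–C(I)=CH2; 1-OH; 2-O-angelate; 3β,4β-oxirane) | C=C(I)[C@H]1C[C@H]2O[C@@]2(C)[C@@H](OC(=O)/C(C)=C\C)[C@H]1O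
F7 | step 4 | 4-methylpent-3-enal | CC(C)=CCC=O
F8 | step 4 | C8-epimeric mixture of 14 | C=C(C(O)CC=C(C)C)[C@H]1C[C@H]2O[C@@]2(C)[C@@H](OC(=O)/C(C)=C\C)[C@H]1O
F9 | step 3 | 1-O-TBS ether of 2 | CC1=CC=C[C@H](O[Si](C)(C)C(C)(C)C)[C@@H]1O
F10 | step 3 | 1-O-TBS-2-O-acetyl derivative of 2 | CC1=CC=C[C@H](O[Si](C)(C)C(C)(C)C)[C@@H]1OC(C)=O
F11 | step 3 | 2-O-acetyl derivative of 2 | CC1=CC=C[C@H](O)[C@@H]1OC(C)=O
F12 | step 3 | 2-O-acetate of 7 (both C8 epimers) | CC1=CC=C[C@H](OC(OC)(CC=C(C)C)C(Br)=C)[C@@H]1OC(C)=O
F13 | step 3 | 2-O-acetate of 8 (both C8 epimers) | CC1=CC[C@@H]2C(=C)C(OC)(CC=C(C)C)O[C@@H]2[C@@H]1OC(C)=O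
F14 | step 10 | 1-O-TES ether of 13 | C=C(C(=O)CC=C(C)C)[C@H]1C[C@H]2O[C@@]2(C)[C@@H](OC(=O)/C(C)=C\C)[C@H]1O[Si](CC)(CC)CC
F15 | step 10 | 1-O-TES ether of 14 | C=C([C@H](CC=C(C)C)O)[C@H]1C[C@H]2O[C@@]2(C)[C@@H](OC(=O)/C(C)=C\C)[C@H]1O[Si](CC)(CC)CC
F16 | step 10 | 1-O-TES ether of 15 | C=C([C@H](CC=C(C)C)OC(=O)/C(C)=C\C)[C@H]1C[C@H]2O[C@@]2(C)[C@@H](OC(=O)/C(C)=C\C)[C@H]1O[Si](CC)(CC)CC
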